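**Plan**

1. Retrosynthetic cuts: the C6 acetate and a C3 silyl ether; the diene (C13=C16 by carbonyl methylenation, C13–C14 by vinyl addition to a C13 lactone); O–C8 together with C17 (lactonisation onto an 8(17)-alkene); H–C5 and O–C6 (hydroboration of C5=C6); then the C9–C10 bond, which contracts ring B to a five-membered ring; last the C8=C9 alkene (Wittig) and the two C4 methyls.
2. Enabling feature: in ring B the oxygen-bearing C8 lies between the C9 methine that carries the chain and the quaternary C10. Taking C9 out leaves a hydrindane whose C8 is the saturated ketone carbon of the Hajos–Parrish ketone, so ring B can grow from the ring C5–C6–C7–C8–C10 by a 1,2-shift of C10 from C8 to C9.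
3. Forward order: Hajos–Parrish ketone (ring A and the five-membered ring) plus the C9/C11–C13 chain by Wittig reaction; gem-dimethylation; dihydroxylation and mesylation; semipinacol ring expansion to the decalin; then C8, C5/C6, the diene and the acetate.
4. Stereochemistry: C10 from (R)-Hajos–Parrish ketone; C9 from the stereospecific shift (inversion) of a carbinol set by OsO4 on the Z alkene; C8 by oxygen delivery from the axial C9 chain; C5 and C6 by hydroboration anti to C20; C3 by axial hydride delivery.

Key step: step 8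

Remark: atoms keep labdane numbers throughout (C20 = methyl on C10, C17 = carbon on C8; syn/anti refer to the C20 face); the target SMILES is read as (3R,5S,6R,8S,9R,10R), that is a trans-decalin with equatorial oxygens at C3, C6 and C8 and an axial C9 chain anti to C20; (R)-Hajos–Parrish ketone is taken as a catalogue compound.

**Route**

Step 1
Reactants: 1 (3-carboxypropyl)triphenylphosphonium bromide
Product: 3 [4-(dimethylamino)-4-oxobutyl]triphenylphosphonium bromide, via acid chloride 2 (not isolated)
Conditions: (COCl)2, cat. DMF, CH2Cl2, 0 °C to rt; then Me2NH (3 equiv, THF solution), 0 °C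
Reagents that add atoms: dimethylamine, CNC
Why: Acid chloride formation followed by aminolysis (amide synthesis) gives a tertiary amide that later serves as a masked carboxyl group stable to base, hydride and Lewis acid; no stereocentre is formed.

Step 2
Reactants: 3 [4-(dimethylamino)-4-oxobutyl]triphenylphosphonium bromide; 4 (R)-Hajos–Parrish ketone
Product: 6 (Z)-N,N-dimethyl-4-(7a-methyl-5-oxo-2,3,5,6,7,7a-hexahydro-1H-inden-1-ylidene)butanamide (C10 as in 4; C11 cis to C10), via ylide 5 (not isolated)
Conditions: 3 (2.5 equiv), KN(SiMe3)2 (2.4 equiv), THF, −78 to 0 °C; then 4, −78 to 45 °C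
Reagents that add atoms: none
Why: Wittig olefination with a non-stabilised ylide should take the saturated C8 ketone in preference to the less electrophilic enone carbonyl (as in selective olefinations of the Wieland–Miescher ketone) and, as with 17-oxo steroids, should give the Z alkene with C11 cis to the quaternary C10; no stereocentre is formed.

Step 3
Reactants: 6 (Z)-alkylidene enone
Product: 8 (Z)-N,N-dimethyl-4-(4,4,7a-trimethyl-5-oxo-2,4,5,6,7,7a-hexahydro-1H-inden-1-ylidene)butanamide, via monomethyl ketone 7 (not isolated)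
Conditions: KOtBu (3.2 equiv), tBuOH/THF, 0 °C; MeI (6 equiv), 0 °C to rt
Reagents that add atoms: iodomethane, CI
Why: Deconjugative double α-alkylation of the enone through its extended dienolate installs both C4 methyls and moves the alkene to C5=C6; no stereocentre is formed.

Step 4
Reactants: 8 4,4-dimethyl β,γ-enone
Product: 9 C3 alcohol of 8 (C3–OH syn to C20)
Conditions: NaBH4, MeOH/THF, 0 °C
Reagents that add atoms: none
Why: Hydride reduction of the neopentyl ketone by axial attack on the face anti to C20 should give the equatorial C3 alcohol, as with 4,4-dimethyl-3-oxo steroids and triterpenoids.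

Step 5
Reactants: 9 C3 alcohol
Product: 10 C3 tert-butyldimethylsilyl ether of 9
Conditions: tBuMe2SiOTf, 2,6-lutidine, CH2Cl2, −78 to 0 °C
Reagents that add atoms: tert-butyldimethylsilyl trifluoromethanesulfonate, CC(C)(C)[Si](C)(C)OS(=O)(=O)C(F)(F)F
Why: Silyl ether formation with the reactive triflate protects the hindered C3 hydroxyl, which keeps C3 and C6 distinguishable at the end; no stereocentre is formed.

Step 6
Reactants: 10 silyl ether
Product: 12 8,9-diol (C8–OH anti to C20; 9R), via osmate ester 11 (not isolated)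
Conditions: OsO4 (0.03 equiv), N-methylmorpholine N-oxide (1.2 equiv), acetone/H2O, 0 °C to rt
Reagents that add atoms: osmium tetroxide, O=[Os](=O)(=O)=O; N-methylmorpholine N-oxide, C[N+]1([O-])CCOCC1; water, O
Why: Catalytic syn-dihydroxylation (Upjohn conditions) should take the exocyclic C8=C9 alkene and leave C5=C6, whose C5 is flanked by two quaternary carbons, and should add anti to the adjacent C20 methyl, so the Z geometry sets C8 (OH anti to C20) and C9 (R).

Step 7
Reactants: 12 8,9-diol
Product: 13 9-methanesulfonate of 12 (9R)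
Conditions: MsCl (1.3 equiv), Et3N, CH2Cl2, −20 °C
Reagents that add atoms: methanesulfonyl chloride, CS(=O)(=O)Cl
Why: Sulfonylation takes the secondary C9 hydroxyl and leaves the tertiary C8 hydroxyl; C9 keeps its configuration.

Step 8
Reactants: 13 9-methanesulfonate
Product: 15 ring-expanded ketone 3-[6-(tert-butyldimethylsilyloxy)-5,5,8a-trimethyl-2-oxo-1,2,3,5,6,7,8,8a-octahydronaphthalen-1-yl]-N,N-dimethylpropanamide (9R; chain anti to C20), via aluminium alkoxide 14 (not isolated)
Conditions: Et3Al (4 equiv, hexane solution), CH2Cl2, −78 to −30 °C; aq. KNaC4H4O6 work-up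
Reagents that add atoms: none
Why: Et3Al converts the C8 hydroxyl into an aluminium alkoxide and activates the C9 mesylate, and the C8–C10 bond then migrates to C9 as the mesylate leaves while the alkoxide oxygen becomes the C8 carbonyl; this is a semipinacol rearrangement of a 2-sulfonyloxy tertiary alcohol, closest to the organoaluminium-promoted 1,2-shifts of β-mesyloxy alcohols and the D-homoannulation of 17-hydroxy-20-sulfonyloxy steroids. No ring is closed by cyclisation: ring B arises from the five-membered ring C5–C6–C7–C8–C10 by insertion of C9 between C8 and C10. The new C9 stereocentre is fixed by the stereospecific shift, with inversion at C9 (anti to the departing mesylate) and retention at C10, so the 9R carbinol gives the 9R ketone with the chain anti to C20. The step needs C10 rather than C7 to migrate and no epoxide closure: in the preferred rotamer about C8–C9 the C9 hydrogen occupies the hindered inside position on the C20 face, which puts the mesylate anti-periplanar to C8–C10, and the quaternary allylic C10 is also the better migrating group, whereas epoxide closure would need the mesylate inside. The non-basic, cold medium should keep the new α-stereocentre and the β,γ-alkene in place.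

Step 9
Reactants: 15 ring-expanded ketone
Product: 16 8(17)-methylene compound 3-[6-(tert-butyldimethylsilyloxy)-5,5,8a-trimethyl-2-methylidene-1,2,3,5,6,7,8,8a-octahydronaphthalen-1-yl]-N,N-dimethylpropanamide
Conditions: Zn, CH2Br2, TiCl4, THF (reagent pre-formed, 0 °C); then 15, CH2Cl2, 0 °C to rt
Reagents that add atoms: dibromomethane, BrCBr
Why: Takai–Lombardo methylenation is non-basic, so the C9 centre next to the ketone should not epimerise, the β,γ-alkene should not move into conjugation, and the amide is left alone.

Step 10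
Reactants: 16 8(17)-methylene compound
Product: 18 iodolactone (cis-fused δ-lactone; O–C8 syn to the C9 chain; CH2I syn to C20), via iminium lactone 17 (not isolated)
Conditions: I2 (3 equiv), NaHCO3, THF/H2O, 0 °C to rt, dark; Na2S2O3 work-up
Reagents that add atoms: iodine, II; water, O
Why: Iodolactonisation of the unsaturated tertiary amide (6-exo attack of the amide oxygen on the tertiary C8 of the iodonium ion, then hydrolysis of the iminium lactone) sets C8, because the C9 chain is axial (favoured by allylic 1,3-strain with the exocyclic methylene) and can reach only the equatorial position of C8, which puts oxygen syn to the chain and C17 syn to C20.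

Step 11
Reactants: 18 iodolactone
Product: 19 lactone (C17 methyl)
Conditions: Bu3SnH (3 equiv, 0.3 M), AIBN (cat.), toluene, 80 °C
Reagents that add atoms: none
Why: Radical-chain dehalogenation turns the neopentyl iodide into the C17 methyl, and the high stannane concentration lets hydrogen transfer outrun a 1,2-acyloxy shift; no stereocentre changes.

Step 12
Reactants: 19 lactone
Product: 21 triol (C6–OH anti to C20; H5 anti to C20; C8–OH; C13–OH), via borane adduct 20 (not isolated)
Conditions: BH3·SMe2 (8 equiv), THF, 0 to 60 °C; then NaOH, H2O2, 0 °C to rt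
Reagents that add atoms: hydrogen peroxide, OO
Why: Hydroboration–oxidation adds H–B syn to C5=C6 from the face anti to the C20 and axial C4 methyls, with boron on the less substituted C6, which sets the trans ring fusion and the equatorial C6 hydroxyl, and the excess borane reduces the lactone cleanly to the C8/C13 diol.

Step 13
Reactants: 21 triol
Product: 23 6-hydroxy δ-lactone, via lactol 22 (not isolated)
Conditions: TEMPO (0.2 equiv), PhI(OAc)2 (2.5 equiv), CH2Cl2, rt
Reagents that add atoms: none
Why: Oxoammonium oxidation takes the primary C13 alcohol in preference to the hindered secondary C6 alcohol, the aldehyde is trapped by the C8 hydroxyl as the lactol, and this is oxidised on to the lactone (oxidative lactonisation of a 1,5-diol).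

Step 14
Reactants: 23 6-hydroxy δ-lactone
Product: 24 hydroxy vinyl ketone (in equilibrium with its cyclic C13 hemiketal)
Conditions: CH2=CHMgBr (3 equiv), THF, −78 °C; aq. NH4Cl at −78 °C
Reagents that add atoms: vinylmagnesium bromide, C=C[Mg]Br
Why: Mono-addition of a Grignard reagent to a lactone at low temperature stops at the tetrahedral magnesium hemiketal, which should survive until the cold quench has destroyed the excess reagent.

Step 15
Reactants: 24 hydroxy vinyl ketone
Product: 25 diene diol (3-O-silyl 6-deacetyl target)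
Conditions: Ph3PCH3Br (6 equiv), KOtBu (5.5 equiv), THF, 0 °C; then 24, 0 °C to rt
Reagents that add atoms: methyltriphenylphosphonium bromide, C[P+](c1ccccc1)(c1ccccc1)c1ccccc1.[Br-]
Why: Wittig methylenation of the enone carbonyl (1,2-addition of the non-stabilised ylide to the open hydroxy ketone, which the basic medium frees from the hemiketal) completes the 2-substituted buta-1,3-diene.

Step 16
Reactants: 25 diene diol
Product: 26 3-O-tert-butyldimethylsilyl ether of the target
Conditions: Ac2O, pyridine, DMAP (cat.), CH2Cl2, 0 °C to rt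
Reagents that add atoms: acetic anhydride, CC(=O)OC(C)=O
Why: DMAP-catalysed acylation esterifies the secondary C6 hydroxyl, while the tertiary C8 hydroxyl should not react under these conditions and C3 is still silylated.

Step 17
Reactants: 26 3-O-silyl ether of the target
Product: 27 (3R,5S,6R,8S,9R,10R)-3,8-dihydroxylabda-13(16),14-dien-6-yl acetate
Conditions: HF·pyridine, pyridine/THF, 0 °C to rt
Reagents that add atoms: none
Why: Fluoride-mediated silyl ether cleavage under buffered conditions should leave the acetate, the tertiary alcohol and the diene untouched.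

**Compound list**

1 | (3-carboxypropyl)triphenylphosphonium bromide | OC(=O)CCC[P+](c1ccccc1)(c1ccccc1)c1ccccc1.[Br-] | starting material
2 | (4-chloro-4-oxobutyl)triphenylphosphonium bromide (acid chloride) | ClC(=O)CCC[P+](c1ccccc1)(c1ccccc1)c1ccccc1.[Br-] | intermediate (not isolated)
3 | [4-(dimethylamino)-4-oxobutyl]triphenylphosphonium bromide | CN(C)C(=O)CCC[P+](c1ccccc1)(c1ccccc1)c1ccccc1.[Br-] | intermediate
4 | (R)-Hajos–Parrish ketone, (7aR)-7a-methyl-2,3,7,7a-tetrahydro-1H-indene-1,5(6H)-dione | C[C@@]12CCC(=O)C=C1CCC2=O | starting material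
5 | N,N-dimethyl-4-(triphenylphosphoranylidene)butanamide (ylide of 3) | CN(C)C(=O)CCC=P(c1ccccc1)(c1ccccc1)c1ccccc1 | intermediate (not isolated)
6 | (Z)-N,N-dimethyl-4-(7a-methyl-5-oxo-2,3,5,6,7,7a-hexahydro-1H-inden-1-ylidene)butanamide; C10 as in 4; C11 cis to C10 | C[C@@]12CCC(=O)C=C1CC/C2=C/CCC(=O)N(C)C | intermediate
7 | 4-monomethyl ketone (as 8 with one methyl on C4; both C4 epimers) | C[C@@]12CCC(=O)C(C)C1=CC/C2=C/CCC(=O)N(C)C | intermediate (not isolated)
8 | (Z)-N,N-dimethyl-4-(4,4,7a-trimethyl-5-oxo-2,4,5,6,7,7a-hexahydro-1H-inden-1-ylidene)butanamide | C[C@@]12CCC(=O)C(C)(C)C1=CC/C2=C/CCC(=O)N(C)C | intermediate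
9 | C3 alcohol of 8; C3–OH syn to C20 | C[C@@]12CC[C@@H](O)C(C)(C)C1=CC/C2=C/CCC(=O)N(C)C | intermediate
10 | C3 tert-butyldimethylsilyl ether of 9 | C[C@@]12CC[C@@H](O[Si](C)(C)C(C)(C)C)C(C)(C)C1=CC/C2=C/CCC(=O)N(C)C | intermediate
11 | cyclic osmate ester of 10 across C8–C9; both oxygens anti to C20 | C[C@@]12CC[C@@H](O[Si](C)(C)C(C)(C)C)C(C)(C)C1=CC[C@]23O[Os](=O)(=O)O[C@@H]3CCC(=O)N(C)C | intermediate (not isolated)
12 | 8,9-diol; C8–OH anti to C20; 9R | C[C@@]12CC[C@@H](O[Si](C)(C)C(C)(C)C)C(C)(C)C1=CC[C@@]2(O)[C@H](O)CCC(=O)N(C)C | intermediate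
13 | 9-methanesulfonate of 12; 9R | C[C@@]12CC[C@@H](O[Si](C)(C)C(C)(C)C)C(C)(C)C1=CC[C@@]2(O)[C@H](OS(C)(=O)=O)CCC(=O)N(C)C | intermediate
14 | diethylaluminium C8 alkoxide of 13 | C[C@@]12CC[C@@H](O[Si](C)(C)C(C)(C)C)C(C)(C)C1=CC[C@@]2(O[Al](CC)CC)[C@H](OS(C)(=O)=O)CCC(=O)N(C)C | intermediate (not isolated)
15 | ring-expanded ketone 3-[6-(tert-butyldimethylsilyloxy)-5,5,8a-trimethyl-2-oxo-1,2,3,5,6,7,8,8a-octahydronaphthalen-1-yl]-N,N-dimethylpropanamide; 9R; chain anti to C20 | CN(C)C(=O)CC[C@@H]1[C@]2(C)CC[C@@H](O[Si](C)(C)C(C)(C)C)C(C)(C)C2=CCC1=O | intermediate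
16 | 8(17)-methylene compound (C8=CH2 in place of the C8 carbonyl of 15) | CN(C)C(=O)CC[C@@H]1[C@]2(C)CC[C@@H](O[Si](C)(C)C(C)(C)C)C(C)(C)C2=CCC1=C | intermediate
17 | iodo iminium lactone iodide (O–C8 bond formed; C13=N+Me2) | C[N+](C)=C1CC[C@@H]2[C@]3(C)CC[C@@H](O[Si](C)(C)C(C)(C)C)C(C)(C)C3=CC[C@]2(CI)O1.[I-] | intermediate (not isolated)
18 | iodolactone; cis-fused δ-lactone; O–C8 syn to the C9 chain; CH2I syn to C20 | O=C1CC[C@@H]2[C@]3(C)CC[C@@H](O[Si](C)(C)C(C)(C)C)C(C)(C)C3=CC[C@]2(CI)O1 | intermediate
19 | lactone with C17 methyl | O=C1CC[C@@H]2[C@]3(C)CC[C@@H](O[Si](C)(C)C(C)(C)C)C(C)(C)C3=CC[C@]2(C)O1 | intermediate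
20 | borane adduct; boron on C6 anti to C20; lactone reduced to the bis(boryl ether) | BOCCC[C@@H]1[C@]2(C)CC[C@@H](O[Si](C)(C)C(C)(C)C)C(C)(C)[C@H]2[C@H](B)C[C@]1(C)OB | intermediate (not isolated)
21 | triol; trans-decalin; C6–OH anti to C20; tertiary C8–OH; primary C13–OH | OCCC[C@@H]1[C@]2(C)CC[C@@H](O[Si](C)(C)C(C)(C)C)C(C)(C)[C@H]2[C@H](O)C[C@]1(C)O | intermediate
22 | lactol (C13 hemiacetal with the C8 oxygen; both anomers) | OC1CC[C@@H]2[C@]3(C)CC[C@@H](O[Si](C)(C)C(C)(C)C)C(C)(C)[C@H]3[C@H](O)C[C@]2(C)O1 | intermediate (not isolated)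
23 | 6-hydroxy δ-lactone | O=C1CC[C@@H]2[C@]3(C)CC[C@@H](O[Si](C)(C)C(C)(C)C)C(C)(C)[C@H]3[C@H](O)C[C@]2(C)O1 | intermediate
24 | hydroxy vinyl ketone (open form of the C13 hemiketal) | C=CC(=O)CC[C@@H]1[C@]2(C)CC[C@@H](O[Si](C)(C)C(C)(C)C)C(C)(C)[C@H]2[C@H](O)C[C@]1(C)O | intermediate
25 | diene diol; 3-O-silyl 6-deacetyl target | C=CC(=C)CC[C@@H]1[C@]2(C)CC[C@@H](O[Si](C)(C)C(C)(C)C)C(C)(C)[C@H]2[C@H](O)C[C@]1(C)O | intermediate
26 | 3-O-tert-butyldimethylsilyl ether of the target | C=CC(=C)CC[C@@H]1[C@]2(C)CC[C@@H](O[Si](C)(C)C(C)(C)C)C(C)(C)[C@H]2[C@H](OC(C)=O)C[C@]1(C)O | intermediate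
27 | (3R,5S,6R,8S,9R,10R)-3,8-dihydroxylabda-13(16),14-dien-6-yl acetate | C=CC(=C)CC[C@@H]1[C@]2(C)CC[C@@H](O)C(C)(C)[C@H]2[C@H](OC(C)=O)C[C@]1(C)O | target

**Step count and risks**

Total: 17 steps. Longest linear sequence: 17 steps (1 to 27); 16 steps from the Hajos–Parrish ketone 4.

Steps most likely to fail:

Step 2. The ylide may attack or enolise the enone, and Z selectivity may be incomplete. The fallback sets out from 4. The enone carbonyl is first masked as its dithiolane (HSCH2CH2SH, BF3·OEt2, MeOH, 0 °C; the alkene stays at C4=C5) to give the enone dithiolane F1. Wittig reaction of F1 with ylide 5 under the step 2 conditions gives the (Z)-alkylidene dithiolane F2, from which any E isomer is removed by chromatography. MeI, CaCO3, aq. MeCN then frees the ketone and the route is rejoined at 6.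

Step 8. C7 may migrate in place of C10, or the C8 oxygen may displace the mesylate. The fallback sets out from 13 and uses the oxygen displacement on purpose. K2CO3 in MeOH closes the 8,9-epoxide F3 (inversion at C9). NaN3, NH4Cl, aq. DMF, 90 °C opens it at the secondary C9 (second inversion) to give the azido alcohol F4, which has nitrogen where the mesylate stood. PMe3 in aq. THF gives the amino alcohol F5. NaNO2 in aq. AcOH at 0 °C forms the diazonium ion F6, which undergoes Tiffeneau–Demjanov ring expansion with the same anti-periplanar C10 shift, and the route is rejoined at 15.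

Step 14. A second equivalent of Grignard reagent may add, in 1,2- or conjugate fashion, once the hemiketal opens, and the vinyl ketone may polymerise. The fallback sets out from 23. iBu2AlH in CH2Cl2 at −78 °C reduces the lactone back to the lactol 22. The Ohira–Bestmann reagent (dimethyl 1-diazo-2-oxopropylphosphonate, K2CO3, MeOH) converts its aldehyde form into the terminal alkyne F7. Enyne cross-metathesis with ethene (second-generation Grubbs catalyst, RuCl2(=CHPh)(PCy3)(H2IMes), CH2Cl2, 40 °C) builds the 2-substituted butadiene, and the route is rejoined at 25.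

Further compounds
F1 | step 2 | enone dithiolane (C3 carbonyl of 4 as 1,3-dithiolane; C8 ketone free) | C[C@@]12CCC3(SCCS3)C=C1CCC2=O
F2 | step 2 | (Z)-alkylidene dithiolane (6 with the C3 carbonyl as 1,3-dithiolane) | C[C@@]12CCC3(SCCS3)C=C1CC/C2=C/CCC(=O)N(C)C
F3 | step 8 | 8,9-epoxide (oxygen anti to C20; C9 inverted relative to 13) | C[C@@]12CC[C@@H](O[Si](C)(C)C(C)(C)C)C(C)(C)C1=CC[C@]23O[C@H]3CCC(=O)N(C)C
F4 | step 8 | azido alcohol (azide in the place of the mesylate of 13) | C[C@@]12CC[C@@H](O[Si](C)(C)C(C)(C)C)C(C)(C)C1=CC[C@@]2(O)[C@H](N=[N+]=[N-])CCC(=O)N(C)C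
F5 | step 8 | amino alcohol (NH2 in the place of the mesylate of 13) | C[C@@]12CC[C@@H](O[Si](C)(C)C(C)(C)C)C(C)(C)C1=CC[C@@]2(O)[C@H](N)CCC(=O)N(C)C
F6 | step 8 | diazonium acetate of F5 | C[C@@]12CC[C@@H](O[Si](C)(C)C(C)(C)C)C(C)(C)C1=CC[C@@]2(O)[C@H]([N+]#N)CCC(=O)N(C)C.CC(=O)[O-]
F7 | step 14 | terminal alkyne (C13≡C14H on the C9 chain; C6 and C8 hydroxyls free; C3 silyl ether) | C#CCC[C@@H]1[C@]2(C)CC[C@@H](O[Si](C)(C)C(C)(C)C)C(C)(C)[C@H]2[C@H](O)C[C@]1(C)O
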